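A product curve that flattens tempts me to say that the reagent has run out, but in the blue flask, the one asked about, the subtraction says otherwise. Taking one reagent per product, the last blue reading leaves 0.0592 M of the 0.305 M charged. In the blue flask reagent is the limiting reagent, at half an equivalent, yet the product curve has bent with 0.0592 M of it unused at that reading.

| flask | substrate | reagent | free catalyst | temperature | remark | time |
|---|---|---|---|---|---|---|
| blue | 0.61 M | 0.305 M | 1.2 mM | 110 °C | the very flask that is asked about, followed so far |  |
| ochre | 0.61 M | 0.46 M | 1.2 mM | 116 °C | run made earlier |  |
| flask | 0.61 M | 0.305 M | 1.2 mM | 110 °C |  | 4.0 h |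

blue run (percent of the substrate charged)

| time / h | product / % | substrate / % |
|---|---|---|
| 0.500 | 16.7 | 83.5 |
| 1.33 | 30.5 | 67.3 |
| 2.50 | 37.0 | 62.1 |
| 4.00 | 40.3 | 63.3 |

ochre run (percent of the substrate charged)

| time / min | product / % | substrate / % |
|---|---|---|
| 30.0 | 27.8 | 73.9 |
| 60.0 | 40.9 | 58.2 |
| 90.0 | 45.2 | 54.5 |
| 120 | 49.5 | 52.3 |

(readings scatter by 1 percentage point)

- what is taken out of product is counted as made
- additions bring no volume worth counting

- alder: change nothing and wait 80 min more
- maple: at 4.0 h raise the temperature by 20 K, then wait 80 min
- cedar: at 4.0 h add reagent, 50.0% of the amount charged, then wait 80 min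
- oak: at 4.0 h take out 90% of the product then present, then wait 80 min
- ash: at 4.0 h add free catalyst, 100% of the amount charged, then wait 80 min

* product, in percent of the substrate first charged, at 4.0 h
* the remedy with the largest gain of product, or "none" below 2 percentage points (alder / maple / cedar / oak / ash / none)
* product present, with what was taken out counted in, in percent of the substrate first charged, after maple
* product present, with what was taken out counted in, in percent of the substrate first charged, after cedar

So I follow one catalyst molecule. At each fork it goes round again and makes a product, or it dies, and a dead molecule stops counting. If the rate is k·c(substrate)·c(reagent), k carries the working catalyst, and I need a measure with the concentrations divided out. I call it the reach: the natural logarithm of c(substrate)/c(reagent) now over the same ratio at the charge, divided by the difference of the two charges. This is the integrated second-order form, and it adds up k over time. In the blue flask the last reading gives a reach of 3.69 /M. Its speed is 1.47 /M/h up to the first reading, but 0.522 /M/h over the last interval. A way back would slow it as well, so reading this as dying catalyst is my judgement. On that judgement, I estimate that cedar multiplies the blue flask's rate at 4.0 h by 3.58, through c(reagent). If the fresh catalyst of ash brings the early speed on top of the late one, I estimate that ash multiplies that rate by 3.81. I commit to ash, narrowly, and take the last reading, 40.3%, for the product now.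

The forecast gives 40.6% (39.5% to 41.7%), 41.5% after maple (34% to 44.5%) and 47.5% after cedar (44.5% to 52%). It differs from me on the remedy: “Cedar is the most robust choice”.

The flask gives 39.0%. Ash gains 7.3 percentage points, the largest gain, so the answer is ash. Maple ends at 39.2% and cedar at 39.8%.

    catalyst intermediate B → catalyst intermediate C (k = 0.367 /s, Ea = 102 kJ/mol)
    catalyst intermediate C → free catalyst + product (k = 0.158 /s, Ea = 102 kJ/mol)
    substrate + catalyst intermediate A → catalyst intermediate B (k = 0.810 /M/s, Ea = 81.0 kJ/mol)
    free catalyst → spent catalyst (k = 4.09 × 10⁻⁴ /s, Ea = 117 kJ/mol)
    reagent + free catalyst ⇌ catalyst intermediate A (K = 2.61 /M, k = 1.20 /M/s, Ea = 45.0 kJ/mol, ΔH = −4.00 kJ/mol)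
    (constants at 110 °C)

Reckoned from the simulated product, the flask's reach at 4.0 h is 3.35 /M, with spent catalyst at 97.2%. The neighbouring flask, with reagent cut to 0.18 M, has 98.7% spent catalyst at the same time, and its reach is 3.21 /M. Carrying the read reach of 3.69 /M over to those charges gives 25.0% product, and the neighbouring flask gives 23.9%.

(Readings and results come from a simulation with constants of no real substance.)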